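**Retrosynthetic overview**
1. Feature: quinone C6, side-chain C1′, the acetoxy carbon C2′ and the undecyl tail form one unbroken C14 chain oxygenated at its third carbon, which is (R)-3-hydroxytetradecanoic acid. Ring carbons C1–C5, oxygenated at C2 and C4, show the 1,3-pattern of three head-to-tail acetates, whose last carboxyl carbon is surplus.
2. The C1 carbonyl goes in last: quinone ⇒ 3-methoxy-5-alkylphenol with the side-chain acetate already in place (para-oxidation).
3. Phenol ⇒ 7-hydroxy resorcylate acetonide (O-methylation, acetonide hydrolysis, loss of CO2, silyl-to-acetyl exchange).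
4. The only ring built, the carbocycle, ⇒ open-chain diketo-dioxinone by aldol aromatisation (bond C5–C6).
5. Diketo-dioxinone ⇒ O-TBS Weinreb amide of the hydroxy acid plus the dianion of the keto-dioxinone made from 2,2,6-trimethyl-1,3-dioxin-4-one and acetyl chloride.

Key step: step 5

Assumption: all 1,3-dicarbonyl compounds are drawn as keto tautomers, although they should exist largely as enols.

**Step 1**
Reactants: 1 (R)-3-hydroxytetradecanoic acid
Product: 3 (R)-3-hydroxy-N-methoxy-N-methyltetradecanamide, via HOBt active ester 2 (not isolated)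
Conditions: MeNH(OMe)·HCl, EDC·HCl, HOBt, iPr2NEt, CH2Cl2, 0 °C → rt
Reagents that add atoms: N,O-dimethylhydroxylamine hydrochloride, CNOC.Cl
Why: Carbodiimide/HOBt amide coupling, in which the amine should outcompete the secondary β-hydroxyl for the activated acyl group; C3 takes no part, so the (R) centre is carried through unchanged.

**Step 2**
Reactants: 3 (R)-3-hydroxy-N-methoxy-N-methyltetradecanamide
Product: 4 (R)-3-(tert-butyldimethylsilyloxy)-N-methoxy-N-methyltetradecanamide
Conditions: TBSCl, imidazole, DMF, rt
Reagents that add atoms: tert-butyldimethylsilyl chloride, CC(C)(C)[Si](C)(C)Cl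
Why: Imidazole-promoted O-silylation of a secondary alcohol; the silyl ether removes the acidic OH before the strong-base steps and is a poor leaving group for β-elimination.

**Step 3**
Reactants: 5 2,2,6-trimethyl-4H-1,3-dioxin-4-one; 6 acetyl chloride
Product: 8 2,2-dimethyl-6-(2-oxopropyl)-4H-1,3-dioxin-4-one, via lithium dienolate 7 (not isolated)
Conditions: 5 (2 equiv), LiHMDS (2 equiv, 1 M in THF), THF, −78 °C; then 6 (1 equiv), −78 → 0 °C; 1 M HCl
Reagents that add atoms: none
Why: Vinylogous Claisen-type C-acylation, in which kinetic deprotonation of the C6 methyl group gives the extended dienolate that acid chlorides acylate at the γ-carbon; the surplus dienolate takes up the acidic proton of the product.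

**Step 4**
Reactants: 8 2,2-dimethyl-6-(2-oxopropyl)-4H-1,3-dioxin-4-one; 4 (R)-3-(tert-butyldimethylsilyloxy)-N-methoxy-N-methyltetradecanamide
Product: 10 (R)-6-[6-(tert-butyldimethylsilyloxy)-2,4-dioxoheptadecyl]-2,2-dimethyl-4H-1,3-dioxin-4-one, via dilithio dianion 9 (not isolated)
Conditions: 8 (2 equiv), LDA (4.1 equiv, commercial solution), THF, −78 °C; then 4 (1 equiv), −78 → −20 °C; 1 M HCl to pH 3
Reagents that add atoms: none
Why: β-Dicarbonyl dianion acylation, in which the terminal, last-formed carbanion is the most nucleophilic site and the Weinreb amide stops cleanly at the ketone stage; the low temperature keeps α-deprotonation of the amide in check and the stereocentre is not involved.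

**Step 5**
Reactants: 10 (R)-6-[6-(tert-butyldimethylsilyloxy)-2,4-dioxoheptadecyl]-2,2-dimethyl-4H-1,3-dioxin-4-one
Product: 12 (R)-5-[2-(tert-butyldimethylsilyloxy)tridecyl]-7-hydroxy-2,2-dimethyl-4H-1,3-benzodioxin-4-one, via cyclic aldol carbinol 11 (not isolated)
Conditions: Et3N (5 equiv), CH2Cl2, rt
Reagents that add atoms: none
Why: Et3N reversibly ionises the doubly activated methylenes of 10, and in the dienolate that extends through the heterocycle the dioxinone α-carbon (future quinone C5) adds to the chain C4 ketone (future C6) to give carbinol 11, which loses water and tautomerises to arene 12. This is the known late-stage biomimetic aromatisation of diketo-dioxinones to resorcylate acetonides, the laboratory counterpart of the aldol folding of a tetraketide. The single carbocycle closes in a favoured 6-(enolexo)-exo-trig mode. No lasting stereocentre is made, since the two sp3 centres of 11 vanish on aromatisation and the side-chain (R) centre is not touched. The step needs C–C aldol closure rather than Claisen closure, O-cyclisation to a pyranone or E1cB loss of silanolate. Claisen closure is geometrically excluded because the lactone carbonyl lies trans to the chain across the ring C=C; the chain C5 methylene would have to be deprotonated in an already anionic β-diketonate, which a tertiary amine cannot do at a useful rate, while irreversible aromatisation drains the equilibria toward 12.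

**Step 6**
Reactants: 12 (R)-5-[2-(tert-butyldimethylsilyloxy)tridecyl]-7-hydroxy-2,2-dimethyl-4H-1,3-benzodioxin-4-one
Product: 13 (R)-5-[2-(tert-butyldimethylsilyloxy)tridecyl]-7-methoxy-2,2-dimethyl-4H-1,3-benzodioxin-4-one
Conditions: MeI, K2CO3, acetone, reflux
Reagents that add atoms: iodomethane, CI
Why: Williamson O-methylation; the acetonide ties up the other phenol oxygen, so C7–OH is the only acidic site and the oxygen that ends as the quinone C2 methoxy group is marked unambiguously.

**Step 7**
Reactants: 13 (R)-5-[2-(tert-butyldimethylsilyloxy)tridecyl]-7-methoxy-2,2-dimethyl-4H-1,3-benzodioxin-4-one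
Product: 14 (R)-2-[2-(tert-butyldimethylsilyloxy)tridecyl]-6-hydroxy-4-methoxybenzoic acid
Conditions: 2 M aq KOH, 1,4-dioxane, 70 °C; then 1 M HCl to pH 3, 0 °C
Reagents that add atoms: water, O
Why: Saponification of a salicylate acetonide, in which hydroxide adds to the activated acyl carbon and the ketal fragment collapses with loss of acetone; methanol is left out so that no hindered methyl ester forms, and a secondary TBS ether should tolerate aqueous base.

**Step 8**
Reactants: 14 (R)-2-[2-(tert-butyldimethylsilyloxy)tridecyl]-6-hydroxy-4-methoxybenzoic acid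
Product: 15 (R)-3-[2-(tert-butyldimethylsilyloxy)tridecyl]-5-methoxyphenol
Conditions: DMF, 140 °C, N2
Reagents that add atoms: none
Why: Thermal protodecarboxylation of an electron-rich salicylic acid (ipso-protonation ortho to OH and para to OMe, then loss of CO2), the usual behaviour of 2-hydroxy-4-alkoxy-6-alkylbenzoic acids; the silyl ether stays on here so that the carbinol cannot lactonise onto the carboxyl group.

**Step 9**
Reactants: 15 (R)-3-[2-(tert-butyldimethylsilyloxy)tridecyl]-5-methoxyphenol
Product: 16 (R)-3-(2-hydroxytridecyl)-5-methoxyphenol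
Conditions: 48% aq HF, MeCN, 0 °C → rt
Reagents that add atoms: none
Why: Fluoride-driven desilylation that breaks the O–Si and not the C–O bond, so the configuration is retained; the homobenzylic carbinol has no tendency to ionise under these conditions.

**Step 10**
Reactants: 16 (R)-3-(2-hydroxytridecyl)-5-methoxyphenol
Product: 17 (R)-1-(3-acetoxy-5-methoxyphenyl)tridecan-2-yl acetate
Conditions: Ac2O, pyridine, DMAP (cat.), CH2Cl2, 0 °C → rt
Reagents that add atoms: acetic anhydride, CC(=O)OC(C)=O
Why: DMAP-catalysed exhaustive O-acetylation of phenol and carbinol, which avoids having to acylate an alcohol selectively beside a more reactive phenol; the reaction takes place at oxygen, so the stereocentre is retained.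

**Step 11**
Reactants: 17 (R)-1-(3-acetoxy-5-methoxyphenyl)tridecan-2-yl acetate
Product: 18 (R)-1-(3-hydroxy-5-methoxyphenyl)tridecan-2-yl acetate
Conditions: pyrrolidine (1.1 equiv), CH2Cl2, 0 °C
Reagents that add atoms: none
Why: Chemoselective aminolysis, in which the aryl acetate with its phenoxide leaving group is cleaved by a secondary amine at 0 °C while an unactivated secondary alkyl acetate is inert.

**Step 12**
Reactants: 18 (R)-1-(3-hydroxy-5-methoxyphenyl)tridecan-2-yl acetate
Product: 19 2-[(R)-2-acetoxytridecyl]-6-methoxy-1,4-benzoquinone (target)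
Conditions: (KSO3)2NO (2.5 equiv), aq KH2PO4, acetone/H2O, rt
Reagents that add atoms: Fremy's salt (potassium nitrosodisulfonate), [K+].[K+].[O]N(S(=O)(=O)[O-])S(=O)(=O)[O-]
Why: Teuber oxidation; a phenol with a free para position gives the p-quinone, and here that position lies between the methoxy group and the side chain, as known for 3-methoxy-5-alkylphenols, while the near-neutral buffer spares the acetate.

**Compound list**
1 | (R)-3-hydroxytetradecanoic acid | CCCCCCCCCCC[C@H](CC(=O)O)O | starting material
2 | benzotriazol-1-yl (R)-3-hydroxytetradecanoate (HOBt active ester) | CCCCCCCCCCC[C@H](CC(=O)On1nnc2ccccc12)O | intermediate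
3 | (R)-3-hydroxy-N-methoxy-N-methyltetradecanamide | CCCCCCCCCCC[C@H](CC(=O)N(C)OC)O | intermediate
4 | (R)-3-(tert-butyldimethylsilyloxy)-N-methoxy-N-methyltetradecanamide | CCCCCCCCCCC[C@H](CC(=O)N(C)OC)O[Si](C)(C)C(C)(C)C | intermediate
5 | 2,2,6-trimethyl-4H-1,3-dioxin-4-one | CC1=CC(=O)OC(C)(C)O1 | starting material
6 | acetyl chloride | CC(=O)Cl | starting material
7 | lithium dienolate of 5 (lithium 2,2-dimethyl-6-methylidene-1,3-dioxin-4-olate) | [Li+].C=C1C=C([O-])OC(C)(C)O1 | intermediate
8 | 2,2-dimethyl-6-(2-oxopropyl)-4H-1,3-dioxin-4-one | CC(=O)CC1=CC(=O)OC(C)(C)O1 | intermediate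
9 | dilithio dianion of 8 (terminal enolate plus dioxinone dienolate) | [Li+].[Li+].C=C([O-])C=C1C=C([O-])OC(C)(C)O1 | intermediate
10 | (R)-6-[6-(tert-butyldimethylsilyloxy)-2,4-dioxoheptadecyl]-2,2-dimethyl-4H-1,3-dioxin-4-one | CCCCCCCCCCC[C@H](CC(=O)CC(=O)CC1=CC(=O)OC(C)(C)O1)O[Si](C)(C)C(C)(C)C | intermediate
11 | 5-[(R)-2-(tert-butyldimethylsilyloxy)tridecyl]-5-hydroxy-2,2-dimethyl-4a,5-dihydro-1,3-benzodioxine-4,7(6H)-dione (cyclic aldol; C4a and C5 undefined, both lost on dehydration) | CCCCCCCCCCC[C@H](CC1(O)CC(=O)C=C2OC(C)(C)OC(=O)C12)O[Si](C)(C)C(C)(C)C | intermediate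
12 | (R)-5-[2-(tert-butyldimethylsilyloxy)tridecyl]-7-hydroxy-2,2-dimethyl-4H-1,3-benzodioxin-4-one | CCCCCCCCCCC[C@H](Cc1cc(O)cc2OC(C)(C)OC(=O)c12)O[Si](C)(C)C(C)(C)C | intermediate
13 | (R)-5-[2-(tert-butyldimethylsilyloxy)tridecyl]-7-methoxy-2,2-dimethyl-4H-1,3-benzodioxin-4-one | CCCCCCCCCCC[C@H](Cc1cc(OC)cc2OC(C)(C)OC(=O)c12)O[Si](C)(C)C(C)(C)C | intermediate
14 | (R)-2-[2-(tert-butyldimethylsilyloxy)tridecyl]-6-hydroxy-4-methoxybenzoic acid | CCCCCCCCCCC[C@H](Cc1cc(OC)cc(O)c1C(=O)O)O[Si](C)(C)C(C)(C)C | intermediate
15 | (R)-3-[2-(tert-butyldimethylsilyloxy)tridecyl]-5-methoxyphenol | CCCCCCCCCCC[C@H](Cc1cc(O)cc(OC)c1)O[Si](C)(C)C(C)(C)C | intermediate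
16 | (R)-3-(2-hydroxytridecyl)-5-methoxyphenol | CCCCCCCCCCC[C@H](Cc1cc(O)cc(OC)c1)O | intermediate
17 | (R)-1-(3-acetoxy-5-methoxyphenyl)tridecan-2-yl acetate | CCCCCCCCCCC[C@H](Cc1cc(OC(C)=O)cc(OC)c1)OC(C)=O | intermediate
18 | (R)-1-(3-hydroxy-5-methoxyphenyl)tridecan-2-yl acetate | CCCCCCCCCCC[C@H](Cc1cc(O)cc(OC)c1)OC(C)=O | intermediate
19 | 2-[(R)-2-acetoxytridecyl]-6-methoxy-1,4-benzoquinone | CCCCCCCCCCC[C@H](CC1=CC(=O)C=C(OC)C1=O)OC(C)=O | target

**Step count**
Total steps: 12.
Longest linear sequence: 11 (steps 1, 2 and 4–12 from 1). Step 3 is a one-step branch.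

**Steps most likely to fail**

Step 5. The aldol closure through the weakly nucleophilic dioxinone α-carbon may be slow under amine base. β-Elimination of the silyloxy group or O-cyclisation to a pyranone could then consume the open chain. The fallback sets out from 10 and comes back at 14.
- Heating 10 in toluene at 110 °C with benzyl alcohol should expel acetone by retro-[4+2] and give the acylketene F1.
- This is trapped as benzyl (R)-9-(tert-butyldimethylsilyloxy)-3,5,7-trioxoicosanoate F2. Its C2 methylene is a true β-keto ester carbon and a much better aldol donor.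
- Brief treatment with Cs2CO3 in CH2Cl2/iPrOH, followed by AcOH, should aromatise it to benzyl (R)-6-[2-(tert-butyldimethylsilyloxy)tridecyl]-2,4-dihydroxybenzoate F3.
- The C2 hydroxyl is hydrogen-bonded to the ester, so one equivalent of MeI with K2CO3 should methylate only C4–OH. The product is benzyl (R)-6-[2-(tert-butyldimethylsilyloxy)tridecyl]-2-hydroxy-4-methoxybenzoate F4.
- Neutral hydrogenolysis (H2, Pd/C, EtOAc) then gives 14.

Step 4. The strongly basic dianion may deprotonate the amide α-position instead of adding to it. That would lead to proton quench of the dianion and E1cB loss of silanolate. The fallback sets out from 4 and comes back at 10, replacing acylation by aldol addition and oxidation.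
- DIBAL-H in THF at −78 °C should reduce 4 to (R)-3-(tert-butyldimethylsilyloxy)tetradecanal F5.
- The aldehyde is electrophilic enough to capture dianion 9 at −78 °C, faster than any proton transfer. The adduct is 6-[(6R)-6-(tert-butyldimethylsilyloxy)-4-hydroxy-2-oxoheptadecyl]-2,2-dimethyl-4H-1,3-dioxin-4-one F6, whose epimeric carbinol centre is of no consequence.
- Dess–Martin periodinane in CH2Cl2 oxidises this carbinol to 10.

Step 8. Silyl migration or silyl loss in the hot free acid would release the carbinol. Lactonisation onto the neighbouring carboxyl group could then outrun loss of CO2. The fallback sets out from 12 and comes back at 15 by decarboxylating before methylating.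
- With C7–OH still free, hot aqueous KOH in dioxane (about 100 °C) should saponify the acetonide and expel CO2 in the same basic pot. This is the retro-Kolbe–Schmitt behaviour of 2,4-dihydroxy-6-alkylbenzoates, and in this medium the carboxylate cannot lactonise. The product is (R)-5-[2-(tert-butyldimethylsilyloxy)tridecyl]benzene-1,3-diol F7.
- Its two phenols are equivalent, so one equivalent of MeI with K2CO3 in acetone can give only 15 as the mono-ether.
- The price is a statistical methylation with recycling of recovered diol.

**Further compounds**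
F1 | step 5 | (R)-8-(tert-butyldimethylsilyloxy)-2,4,6-trioxononadecylideneketene (acylketene) | CCCCCCCCCCC[C@H](CC(=O)CC(=O)CC(=O)C=C=O)O[Si](C)(C)C(C)(C)C
F2 | step 5 | benzyl (R)-9-(tert-butyldimethylsilyloxy)-3,5,7-trioxoicosanoate | CCCCCCCCCCC[C@H](CC(=O)CC(=O)CC(=O)CC(=O)OCc1ccccc1)O[Si](C)(C)C(C)(C)C
F3 | step 5 | benzyl (R)-6-[2-(tert-butyldimethylsilyloxy)tridecyl]-2,4-dihydroxybenzoate | CCCCCCCCCCC[C@H](Cc1cc(O)cc(O)c1C(=O)OCc1ccccc1)O[Si](C)(C)C(C)(C)C
F4 | step 5 | benzyl (R)-6-[2-(tert-butyldimethylsilyloxy)tridecyl]-2-hydroxy-4-methoxybenzoate | CCCCCCCCCCC[C@H](Cc1cc(OC)cc(O)c1C(=O)OCc1ccccc1)O[Si](C)(C)C(C)(C)C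
F5 | step 4 | (R)-3-(tert-butyldimethylsilyloxy)tetradecanal | CCCCCCCCCCC[C@H](CC=O)O[Si](C)(C)C(C)(C)C
F6 | step 4 | 6-[(6R)-6-(tert-butyldimethylsilyloxy)-4-hydroxy-2-oxoheptadecyl]-2,2-dimethyl-4H-1,3-dioxin-4-one | CCCCCCCCCCC[C@H](CC(O)CC(=O)CC1=CC(=O)OC(C)(C)O1)O[Si](C)(C)C(C)(C)C
F7 | step 8 | (R)-5-[2-(tert-butyldimethylsilyloxy)tridecyl]benzene-1,3-diol | CCCCCCCCCCC[C@H](Cc1cc(O)cc(O)c1)O[Si](C)(C)C(C)(C)C
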